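The cyclobutane is disconnected at its C1–C2 bond (ring numbering: C1 = CH carrying the alkenyl arm, C2 = CH carrying the 3-oxobutyl arm, C3 = CMe2, C4 = CH2). C1 and C2 are neighbouring methines and the C1 arm can be traced back to a carboxyl carbon, so they correspond to C2 and C5 of a 4,4-dimethyl-5-alkylproline ester whose nitrogen bridges them. Excising that nitrogen as N2 joins the two α-carbons and shrinks the pyrrolidine to the four-membered ring with retention. The precursor is the 2,5-cis NH-pyrrolidine methyl ester with the side-chain ketone masked as a dioxolane, built from methyl L-pyroglutamate.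

Key step: step 5

Remark: because C1 is equilibrated after the contraction, the absolute configuration of the target rests on C5 of pyrrolidine 10 alone, so 10 is carried forward only as the pure 2,5-cis isomer.

Step 1
Reactants: 1 methyl L-pyroglutamate
Product: 2 1-benzyl 2-methyl (S)-5-oxopyrrolidine-1,2-dicarboxylate
Conditions: LiHMDS, THF, −78 °C; CbzCl, −78 °C → rt
Reagents that add atoms: benzyl chloroformate, O=C(Cl)OCc1ccccc1
Why: N-Acylation of the lactam, in which LiHMDS removes the most acidic proton (N–H) and the amide anion is trapped by the chloroformate at low temperature, activating the ring carbonyl for steps 2 and 3 without touching C2.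

Step 2
Reactants: 2 1-benzyl 2-methyl (S)-5-oxopyrrolidine-1,2-dicarboxylate
Product: 4 1-benzyl 2-methyl (S)-4,4-dimethyl-5-oxopyrrolidine-1,2-dicarboxylate, via 4-monomethyl lactam 3 (not isolated)
Conditions: LiHMDS (1.1 equiv), THF, −78 °C, MeI; then LiHMDS (1.2 equiv), MeI, −78 → −30 °C, same flask
Reagents that add atoms: iodomethane, CI
Why: Two successive lactam-enolate alkylations (SN2 on MeI), in which the N-acyl lactam is deprotonated kinetically at C4 and not at the C2 α-amino-ester position, the second methylation erases the transient C4 centre, and C2 stays S.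

Step 3
Reactants: 4 1-benzyl 2-methyl (S)-4,4-dimethyl-5-oxopyrrolidine-1,2-dicarboxylate; 5 2-(2-bromoethyl)-2-methyl-1,3-dioxolane
Product: 7 methyl (S)-2-{[(benzyloxy)carbonyl]amino}-4,4-dimethyl-7-(2-methyl-1,3-dioxolan-2-yl)-5-oxoheptanoate, via Grignard reagent 6 (not isolated)
Conditions: 5, Mg, THF, 20–25 °C; then 4, THF, −78 → −40 °C; aq. NH4Cl
Reagents that add atoms: none
Why: Grignard addition to an N-acyl (imide-type) lactam, where the carbamate-activated ring carbonyl is the most electrophilic site at low temperature, has no α-hydrogen to lose, and gives a tetrahedral adduct that opens to the ketone and a carbamate anion so that no second addition occurs; the dioxolane is inert to the organometallic and to the NH4Cl quench.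

Step 4
Reactants: 7 methyl (S)-2-{[(benzyloxy)carbonyl]amino}-4,4-dimethyl-7-(2-methyl-1,3-dioxolan-2-yl)-5-oxoheptanoate
Product: 10 methyl (2S,5S)-4,4-dimethyl-5-[2-(2-methyl-1,3-dioxolan-2-yl)ethyl]pyrrolidine-2-carboxylate, via amino ketone 8 (not isolated), via cyclic imine 9 (not isolated)
Conditions: H2 (1–4 bar), 10% Pd/C, MeOH, rt
Reagents that add atoms: none
Why: Hydrogenolysis of the Cbz group frees the amine, which condenses with the δ-ketone to the five-membered cyclic imine (helped by the gem-dimethyl group), and heterogeneous hydrogenation (intramolecular reductive amination) then delivers hydrogen to the C=N face opposite the C2 ester, setting C5 as S (2,5-cis) under neutral conditions that spare the ketal; any 2,5-trans isomer should be removed here by chromatography because it would feed the enantiomeric series.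

Step 5
Reactants: 10 methyl (2S,5S)-4,4-dimethyl-5-[2-(2-methyl-1,3-dioxolan-2-yl)ethyl]pyrrolidine-2-carboxylate
Product: 12 methyl (1R,2R)-3,3-dimethyl-2-[2-(2-methyl-1,3-dioxolan-2-yl)ethyl]cyclobutane-1-carboxylate (cis), via 1,1-diazene 11 (not isolated)
Conditions: PhI(OH)OTs (2.5 equiv), H2NCO2NH4 (8 equiv), CF3CH2OH, 80 °C
Reagents that add atoms: none
Why: Ammonia released from ammonium carbamate is oxidised by the iodine(III) reagent to an iodonitrene, which aminates the ring nitrogen of 10 electrophilically to give the 1,1-diazene 11; this expels N2 to a singlet 1,4-biradical (ester-stabilised at the former pyrrolidine C2, secondary alkyl at the former C5) whose two radical centres couple to form the cyclobutane C1–C2 bond. The closest known reaction type is the iodonitrene-mediated nitrogen deletion of NH-pyrrolidine-2-carboxylates to cyclobutanes, itself related to the oxidative deamination of N-aminopyrrolidines through 1,1-diazenes. The four-membered ring is closed by intramolecular radical–radical recombination of the 1,4-biradical, a ring contraction by extrusion and not a polar cyclisation. No new stereocentre is made: both methines keep their configuration because the singlet biradical collapses faster than rotation about its C–C bonds, so cis-(2S,5S)-10 should give cis-(1R,2R)-12. The step needs ring closure to outrun β-scission of the pyrrolidine C3–C4 bond (to methyl acrylate and a trisubstituted alkene), and the substrate supports this through the gem-dimethyl group, which holds the biradical in the gauche geometry, and through the ester, which lowers the barrier to N2 loss. The ketone must stay masked because a free methyl ketone would condense with the ring NH or with ammonia, and the excess ammonium carbamate buffers the sulfonic acid released so that the dioxolane should survive.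

Step 6
Reactants: 12 methyl (1R,2R)-3,3-dimethyl-2-[2-(2-methyl-1,3-dioxolan-2-yl)ethyl]cyclobutane-1-carboxylate (cis)
Product: 13 methyl (1S,2R)-3,3-dimethyl-2-[2-(2-methyl-1,3-dioxolan-2-yl)ethyl]cyclobutane-1-carboxylate (trans)
Conditions: NaOMe, MeOH, reflux
Reagents that add atoms: none
Why: Base-mediated epimerisation through the ester enolate (thermodynamic equilibration) sets C1 as S, since the 1,2-trans ring relieves the eclipsing of the two adjacent arms, C2 carries no acidifying group and stays R, methoxide in methanol makes transesterification degenerate, and the ketal is base-stable.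

Step 7
Reactants: 13 methyl (1S,2R)-3,3-dimethyl-2-[2-(2-methyl-1,3-dioxolan-2-yl)ethyl]cyclobutane-1-carboxylate (trans)
Product: 14 (1S,2R)-N-methoxy-N,3,3-trimethyl-2-[2-(2-methyl-1,3-dioxolan-2-yl)ethyl]cyclobutane-1-carboxamide
Conditions: MeNHOMe·HCl, i-PrMgCl, THF, −20 → 0 °C
Reagents that add atoms: N,O-dimethylhydroxylamine hydrochloride, CNOC.Cl
Why: Weinreb amide formation by aminolysis of the ester with the chloromagnesium amide of N,O-dimethylhydroxylamine, a basic and non-Lewis-acidic protocol that leaves the ketal intact and C1 in its thermodynamic trans configuration.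

Step 8
Reactants: 14 (1S,2R)-N-methoxy-N,3,3-trimethyl-2-[2-(2-methyl-1,3-dioxolan-2-yl)ethyl]cyclobutane-1-carboxamide; 15 (3-bromopropoxy)(tert-butyl)dimethylsilane
Product: 17 4-[(tert-butyldimethylsilyl)oxy]-1-{(1S,2R)-3,3-dimethyl-2-[2-(2-methyl-1,3-dioxolan-2-yl)ethyl]cyclobutyl}butan-1-one, via Grignard reagent 16 (not isolated)
Conditions: 15, Mg, THF, rt; then 14, THF, 0 °C → rt; aq. NH4Cl
Reagents that add atoms: none
Why: Weinreb ketone synthesis, in which the primary Grignard reagent adds once to give a magnesium-chelated tetrahedral adduct that collapses to the ketone only on work-up, so no tertiary alcohol forms, and the silyl ether and ketal are inert.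

Step 9
Reactants: 17 4-[(tert-butyldimethylsilyl)oxy]-1-{(1S,2R)-3,3-dimethyl-2-[2-(2-methyl-1,3-dioxolan-2-yl)ethyl]cyclobutyl}butan-1-one
Product: 18 tert-butyl({4-[(1S,2R)-3,3-dimethyl-2-[2-(2-methyl-1,3-dioxolan-2-yl)ethyl]cyclobutyl]pent-4-en-1-yl}oxy)dimethylsilane
Conditions: Ph3PCH3Br, KOt-Bu, THF, 0 °C → rt
Reagents that add atoms: methyltriphenylphosphonium bromide, C[P+](c1ccccc1)(c1ccccc1)c1ccccc1.[Br-]
Why: Wittig methylenation of the ketone with the non-stabilised ylide gives the 1,1-disubstituted alkene with no geometric issue, and any reversible enolisation at C1 under the basic conditions returns to the favoured trans isomer.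

Step 10
Reactants: 18 tert-butyl({4-[(1S,2R)-3,3-dimethyl-2-[2-(2-methyl-1,3-dioxolan-2-yl)ethyl]cyclobutyl]pent-4-en-1-yl}oxy)dimethylsilane
Product: 19 4-[(1R,4S)-4-(5-hydroxypent-1-en-2-yl)-2,2-dimethylcyclobutyl]butan-2-one
Conditions: 1 M aq. HCl, THF, rt
Reagents that add atoms: water, O
Why: Acid-catalysed hydrolysis cleaves the primary TBS ether and the dioxolane in one operation, while dilute acid at room temperature is too weak to protonate the 1,1-disubstituted alkene next to the four-membered ring.

Step 11
Reactants: 19 4-[(1R,4S)-4-(5-hydroxypent-1-en-2-yl)-2,2-dimethylcyclobutyl]butan-2-one; 20 linoleic acid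
Product: 21 4-[(1S,2R)-3,3-dimethyl-2-(3-oxobutyl)cyclobutyl]pent-4-en-1-yl (9Z,12Z)-octadeca-9,12-dienoate (IN0146)
Conditions: EDC·HCl, DMAP (cat.), CH2Cl2, 0 °C → rt, Ar, dark
Reagents that add atoms: none
Why: Steglich esterification (carbodiimide activation with DMAP acyl transfer) acylates the primary alcohol under neutral conditions, so the skipped Z,Z-diene is not isomerised, the methyl ketone and exocyclic alkene are untouched, and the linoleoyl group is kept out of every acidic, basic and organometallic step.

Compound list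
1 | methyl L-pyroglutamate, methyl (S)-5-oxopyrrolidine-2-carboxylate | COC(=O)[C@@H]1CCC(=O)N1 | starting material
2 | 1-benzyl 2-methyl (S)-5-oxopyrrolidine-1,2-dicarboxylate | COC(=O)[C@@H]1CCC(=O)N1C(=O)OCc1ccccc1 | intermediate
3 | 1-benzyl 2-methyl (2S)-4-methyl-5-oxopyrrolidine-1,2-dicarboxylate (C4 epimers, mainly 2,4-trans; centre erased in the second methylation) | COC(=O)[C@@H]1CC(C)C(=O)N1C(=O)OCc1ccccc1 | intermediate
4 | 1-benzyl 2-methyl (S)-4,4-dimethyl-5-oxopyrrolidine-1,2-dicarboxylate | COC(=O)[C@@H]1CC(C)(C)C(=O)N1C(=O)OCc1ccccc1 | intermediate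
5 | 2-(2-bromoethyl)-2-methyl-1,3-dioxolane | CC1(CCBr)OCCO1 | starting material
6 | [2-(2-methyl-1,3-dioxolan-2-yl)ethyl]magnesium bromide | CC1(CC[Mg]Br)OCCO1 | intermediate
7 | methyl (S)-2-{[(benzyloxy)carbonyl]amino}-4,4-dimethyl-7-(2-methyl-1,3-dioxolan-2-yl)-5-oxoheptanoate | COC(=O)[C@H](CC(C)(C)C(=O)CCC1(C)OCCO1)NC(=O)OCc1ccccc1 | intermediate
8 | methyl (S)-2-amino-4,4-dimethyl-7-(2-methyl-1,3-dioxolan-2-yl)-5-oxoheptanoate | COC(=O)[C@H](CC(C)(C)C(=O)CCC1(C)OCCO1)N | intermediate
9 | methyl (S)-4,4-dimethyl-5-[2-(2-methyl-1,3-dioxolan-2-yl)ethyl]-3,4-dihydro-2H-pyrrole-2-carboxylate | COC(=O)[C@@H]1CC(C)(C)C(CCC2(C)OCCO2)=N1 | intermediate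
10 | methyl (2S,5S)-4,4-dimethyl-5-[2-(2-methyl-1,3-dioxolan-2-yl)ethyl]pyrrolidine-2-carboxylate (2,5-cis) | COC(=O)[C@@H]1CC(C)(C)[C@H](CCC2(C)OCCO2)N1 | intermediate
11 | 1,1-diazene (isodiazene) of 10, nitrogen of the (2S,5S)-pyrrolidine carrying a terminal N | COC(=O)[C@@H]1CC(C)(C)[C@H](CCC2(C)OCCO2)[N+]1=[N-] | intermediate
12 | methyl (1R,2R)-3,3-dimethyl-2-[2-(2-methyl-1,3-dioxolan-2-yl)ethyl]cyclobutane-1-carboxylate (cis) | COC(=O)[C@@H]1CC(C)(C)[C@@H]1CCC2(C)OCCO2 | intermediate
13 | methyl (1S,2R)-3,3-dimethyl-2-[2-(2-methyl-1,3-dioxolan-2-yl)ethyl]cyclobutane-1-carboxylate (trans) | COC(=O)[C@H]1CC(C)(C)[C@@H]1CCC2(C)OCCO2 | intermediate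
14 | (1S,2R)-N-methoxy-N,3,3-trimethyl-2-[2-(2-methyl-1,3-dioxolan-2-yl)ethyl]cyclobutane-1-carboxamide | CON(C)C(=O)[C@H]1CC(C)(C)[C@@H]1CCC2(C)OCCO2 | intermediate
15 | (3-bromopropoxy)(tert-butyl)dimethylsilane | CC(C)(C)[Si](C)(C)OCCCBr | starting material
16 | {3-[(tert-butyldimethylsilyl)oxy]propyl}magnesium bromide | CC(C)(C)[Si](C)(C)OCCC[Mg]Br | intermediate
17 | 4-[(tert-butyldimethylsilyl)oxy]-1-{(1S,2R)-3,3-dimethyl-2-[2-(2-methyl-1,3-dioxolan-2-yl)ethyl]cyclobutyl}butan-1-one | CC(C)(C)[Si](C)(C)OCCCC(=O)[C@H]1CC(C)(C)[C@@H]1CCC2(C)OCCO2 | intermediate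
18 | tert-butyl({4-[(1S,2R)-3,3-dimethyl-2-[2-(2-methyl-1,3-dioxolan-2-yl)ethyl]cyclobutyl]pent-4-en-1-yl}oxy)dimethylsilane | C=C(CCCO[Si](C)(C)C(C)(C)C)[C@H]1CC(C)(C)[C@@H]1CCC2(C)OCCO2 | intermediate
19 | 4-[(1R,4S)-4-(5-hydroxypent-1-en-2-yl)-2,2-dimethylcyclobutyl]butan-2-one | C=C(CCCO)[C@H]1CC(C)(C)[C@@H]1CCC(C)=O | intermediate
20 | linoleic acid, (9Z,12Z)-octadeca-9,12-dienoic acid | CCCCC/C=C\C/C=C\CCCCCCCC(=O)O | starting material
21 | IN0146, 4-[(1S,2R)-3,3-dimethyl-2-(3-oxobutyl)cyclobutyl]pent-4-en-1-yl (9Z,12Z)-octadeca-9,12-dienoate | C=C(CCCOC(=O)CCCCCCC/C=C\C/C=C\CCCCC)[C@H]1CC(C)(C)[C@@H]1CCC(C)=O | target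

Total step count: 11.
Longest linear sequence: 11 steps (1 → 21). The Grignard reagents 6 and 16 are made and used within steps 3 and 8, and 5, 15 and 20 are commercial.

Steps most likely to fail

Step 5. The 1,4-biradical may fragment by β-scission faster than it closes. Amination of a nitrogen flanked by two substituted carbons may be slow. The ketal may be lost at 80 °C, after which the freed ketone would condense with the amine. The fallback separates N–N bond formation from nitrogen loss and avoids both acid and heat. Setting out from 10, the nitrogen would be nitrosated (tert-butyl nitrite, CH2Cl2, rt) to methyl (2S,5S)-4,4-dimethyl-5-[2-(2-methyl-1,3-dioxolan-2-yl)ethyl]-1-nitrosopyrrolidine-2-carboxylate F1. This would be reduced (Zn dust, aq. NH4Cl, MeOH, 0 °C) to methyl (2S,5S)-1-amino-4,4-dimethyl-5-[2-(2-methyl-1,3-dioxolan-2-yl)ethyl]pyrrolidine-2-carboxylate F2. The isolated hydrazine would then be oxidised at −20 to 0 °C (PhI(OAc)2 in CH2Cl2, or classically yellow HgO), the established oxidative deamination of 1,1-disubstituted hydrazines. This generates the same 1,1-diazene 11 under cold, neutral conditions, where collapse of the biradical is favoured over scission, and the sequence comes back to the route at 12.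

Step 3. Addition at the neopentyl-type lactam carbonyl may be slow enough that the organomagnesium attacks the methyl ester or the carbamate carbonyl instead (loss of the N-protecting group), and the β-ketal Grignard reagent may decompose before it reacts. The fallback makes the same C–C bond with a slim sp-nucleophile that has no β-hydrogen and reliably stops at the ketone. 2-Ethynyl-2-methyl-1,3-dioxolane F3 would be prepared from but-3-yn-2-one and ethylene glycol (TsOH cat., benzene, Dean–Stark) and lithiated (n-BuLi, THF, −78 °C) to [(2-methyl-1,3-dioxolan-2-yl)ethynyl]lithium F4. Setting out from 4, this acetylide would open the lactam at −78 °C to the ynone methyl (S)-2-{[(benzyloxy)carbonyl]amino}-4,4-dimethyl-7-(2-methyl-1,3-dioxolan-2-yl)-5-oxohept-6-ynoate F5. Hydrogenation over Pd/C in MeOH would then saturate the triple bond, remove the Cbz group and effect the reductive cyclisation in one operation, coming back to the route at 10.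

Step 6. Enolisation of the strained cyclobutyl ester may be slow, or the equilibrium may leave cis material, so that epimerisation is incomplete. The fallback moves the equilibration to a more acidic carbonyl. Setting out from 12, the cis ester would be carried unchanged through the Weinreb protocol of step 7 to (1R,2R)-N-methoxy-N,3,3-trimethyl-2-[2-(2-methyl-1,3-dioxolan-2-yl)ethyl]cyclobutane-1-carboxamide F6. The Grignard addition of step 8 would then give the cis ketone 4-[(tert-butyldimethylsilyl)oxy]-1-{(1R,2R)-3,3-dimethyl-2-[2-(2-methyl-1,3-dioxolan-2-yl)ethyl]cyclobutyl}butan-1-one F7. This would be equilibrated with DBU in CH2Cl2 (or K2CO3 in MeOH) at rt, where the α-proton is far easier to remove and the bulkier acyl group raises the trans preference, coming back to the route at 17.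

Further compounds
F1 | step 5 | methyl (2S,5S)-4,4-dimethyl-5-[2-(2-methyl-1,3-dioxolan-2-yl)ethyl]-1-nitrosopyrrolidine-2-carboxylate | COC(=O)[C@@H]1CC(C)(C)[C@H](CCC2(C)OCCO2)N1N=O
F2 | step 5 | methyl (2S,5S)-1-amino-4,4-dimethyl-5-[2-(2-methyl-1,3-dioxolan-2-yl)ethyl]pyrrolidine-2-carboxylate | COC(=O)[C@@H]1CC(C)(C)[C@H](CCC2(C)OCCO2)N1N
F3 | step 3 | 2-ethynyl-2-methyl-1,3-dioxolane | C#CC1(C)OCCO1
F4 | step 3 | [(2-methyl-1,3-dioxolan-2-yl)ethynyl]lithium | [Li]C#CC1(C)OCCO1
F5 | step 3 | methyl (S)-2-{[(benzyloxy)carbonyl]amino}-4,4-dimethyl-7-(2-methyl-1,3-dioxolan-2-yl)-5-oxohept-6-ynoate | COC(=O)[C@H](CC(C)(C)C(=O)C#CC1(C)OCCO1)NC(=O)OCc1ccccc1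
F6 | step 6 | (1R,2R)-N-methoxy-N,3,3-trimethyl-2-[2-(2-methyl-1,3-dioxolan-2-yl)ethyl]cyclobutane-1-carboxamide (cis) | CON(C)C(=O)[C@@H]1CC(C)(C)[C@@H]1CCC2(C)OCCO2
F7 | step 6 | 4-[(tert-butyldimethylsilyl)oxy]-1-{(1R,2R)-3,3-dimethyl-2-[2-(2-methyl-1,3-dioxolan-2-yl)ethyl]cyclobutyl}butan-1-one (cis) | CC(C)(C)[Si](C)(C)OCCCC(=O)[C@@H]1CC(C)(C)[C@@H]1CCC2(C)OCCO2
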